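A direct plan would tribrominate 4-methylcatechol A1 to 3,4,6-tribromo-5-methylcatechol A2 and dehydrogenate A2 to the o-quinone A3. A3 would then tautomerise to the p-quinone methide A4, which would add water to give the benzyl alcohol A5; addition of A5 to a second molecule of A4 would close the dibenzyl ether.
Its weakest steps would be:
- The tautomerisation of A3 to A4 followed by double 1,6-addition, which makes both C–O bonds: it has no preparative precedent as an ether synthesis, depends on exactly half an equivalent of water, and must suppress aryl ether oligomers and over-oxidation to the aldehyde while four free phenols are present.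
- The oxidation of A2 to the electrophilic tribromo-o-quinone A3: A3 has to be isolated without aqueous work-up and is itself an oxidant for every catechol formed after it.
- The catechol → quinone → catechol redox detour from A1, used to functionalise one benzylic C–H: it builds the central C–O–C bond last, on unprotected catechols, so all the risk falls on the complete skeleton.

**Retrosynthetic overview**
- The CH2–O–CH2 bridge, the ring carbons C1/C1′ it is attached to and the bromine-bearing C2/C2′ are read as bis(3-bromoprop-2-ynyl) ether, made in one step from dipropargyl ether.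
- The remaining C3(Br)–C4(O)–C5(O)–C6(Br) of each ring is the diene of 3,4-bis(benzyloxy)-2,5-dibromothiophene 1,1-dioxide.
- Key disconnection: the C2–C3 and C6–C1 bonds of both benzene rings (four C–C bonds), formed in a twofold Diels–Alder reaction with cheletropic loss of SO2. Both rings are built in the same operation, after the ether, with all six bromines and four oxygens already in place.
- The design has no quinone, no quinone methide and no late C–O bond formation; the only step after ring construction is O-debenzylation.

Key step: step 5

Remark: the target is achiral, so no stereocentre has to be set; dimethyldioxirane is assumed to be used as a freshly prepared acetone solution.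

Step 1
Reactants: 1 dipropargyl ether (3-(prop-2-yn-1-yloxy)prop-1-yne)
Product: 2 bis(3-bromoprop-2-yn-1-yl) ether
Conditions: NBS (2.3 equiv), AgNO3 (10 mol%), acetone, rt, dark; used cold and promptly as a solution
Reagents that add atoms: N-bromosuccinimide, O=C1CCC(=O)N1Br
Why: Silver-acetylide-mediated electrophilic bromination of terminal alkynes is a standard reaction that tolerates propargylic ethers and should cap both alkynes with bromine.

Step 2
Reactants: 3 3,4-dimethoxythiophene
Product: 4 3,4-bis(benzyloxy)thiophene
Conditions: BnOH (4 equiv), p-TsOH·H2O (10 mol%), toluene, 100 °C, MeOH removed over 4 Å molecular sieves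
Reagents that add atoms: benzyl alcohol, OCc1ccccc1
Why: Acid-catalysed transetherification of 3,4-dimethoxythiophene (C-protonation, addition of the alcohol to the oxocarbenium ion, loss of methanol) is the usual entry to 3,4-dialkoxythiophenes from primary alcohols and is driven by removal of methanol.

Step 3
Reactants: 4 3,4-bis(benzyloxy)thiophene
Product: 5 3,4-bis(benzyloxy)-2,5-dibromothiophene
Conditions: NBS (2.05 equiv), DMF, 0 °C, dark; product kept cold and used soon
Reagents that add atoms: N-bromosuccinimide, O=C1CCC(=O)N1Br
Why: Electrophilic aromatic bromination should take the only two free positions, both α to sulfur and activated by the neighbouring alkoxy groups, while the polar medium in the dark avoids radical bromination of the benzyl CH2 groups.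

Step 4
Reactants: 5 3,4-bis(benzyloxy)-2,5-dibromothiophene
Product: 7 3,4-bis(benzyloxy)-2,5-dibromothiophene 1,1-dioxide, via thiophene 1-oxide 6 (not isolated)
Conditions: dimethyldioxirane (about 0.08 M in acetone, 3 equiv), CH2Cl2, −20 °C → rt, dark; evaporation only, no aqueous work-up
Reagents that add atoms: dimethyldioxirane, CC1(C)OO1
Why: Stepwise S-oxidation of a thiophene to its 1,1-dioxide by a neutral dioxirane is a known reaction that leaves only acetone behind, and the four substituents should keep the 1-oxide and the dioxide from dimerising.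

Step 5
Reactants: 2 bis(3-bromoprop-2-yn-1-yl) ether; 7 3,4-bis(benzyloxy)-2,5-dibromothiophene 1,1-dioxide (two molecules per molecule of 2)
Product: 11 bis[4,5-bis(benzyloxy)-2,3,6-tribromobenzyl] ether, via bridged sulfone mono-adduct 8 (not isolated), via mono-arene bromoalkyne 9 (not isolated), via bridged sulfone second adduct 10 (not isolated)
Conditions: 7 (2.4 equiv), chlorobenzene (0.2 M), 130 °C, Ar, dark, BHT (2 mol%), solid NaHCO3 as acid scavenger
Reagents that add atoms: none
Why: Each bromoalkyne should undergo a thermal [4+2] cycloaddition with the s-cis-locked, non-aromatic diene of 7 to give a 7-thiabicyclo[2.2.1]hepta-2,5-diene 7,7-dioxide (8, then 10), which loses SO2 by cheletropic extrusion because the product is a benzene ring. The closest known reaction type is the Diels–Alder reaction of tetrasubstituted (for example tetrahalo) thiophene 1,1-dioxides with alkynes, which gives fully substituted benzenes in the same way. Each benzene ring closes by one intermolecular [4+2] event that forms C2–C3 and C6–C1 together, so no ring-size or strain question arises, and the two events are independent because the CH2–O–CH2 spacer insulates the alkynes. No stereocentre remains, since the bridgehead centres of 8 and 10 are erased on aromatisation. No regioselectivity is needed because 7 is symmetrical and either orientation of the unsymmetrical alkyne gives the same arene; the chemoselectivity needed, cross-cycloaddition over self-dimerisation of the diene, is secured by the tetrasubstitution of 7, and the small excess of 7 covers thermal loss. The diene is ambiphilic (the alkoxy groups raise its HOMO, the sulfonyl group lowers its LUMO), so the moderately electron-poor bromoalkyne should find a workable frontier-orbital gap at 130 °C.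

Step 6
Reactants: 11 bis[4,5-bis(benzyloxy)-2,3,6-tribromobenzyl] ether
Product: 13 bis(2,3,6-tribromo-4,5-dihydroxybenzyl) ether, via cyclic chloroboronate 12 (not isolated)
Conditions: BCl3 (1 M in CH2Cl2, 8 equiv), C6HMe5 (12 equiv), CH2Cl2, −78 °C; then THF–H2O, −78 → 0 °C; EtOAc extraction, no alcohol and no base in the work-up
Reagents that add atoms: none
Why: Lewis-acid debenzylation of aryl benzyl ethers with a cation scavenger should cleave the four hindered, twisted ArO–CH2Ph bonds at low temperature, the benzyl cations being trapped by pentamethylbenzene, whereas the central ether lies between two electron-poor 2,6-dibrominated benzyl groups (a substitution pattern known to make benzyl ethers acid-resistant) and should neither coordinate nor ionise; water then hydrolyses the boron ester 12.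

**Compound list**
1 | dipropargyl ether (3-(prop-2-yn-1-yloxy)prop-1-yne) | C#CCOCC#C | starting material
2 | bis(3-bromoprop-2-yn-1-yl) ether | BrC#CCOCC#CBr | intermediate
3 | 3,4-dimethoxythiophene | COc1cscc1OC | starting material
4 | 3,4-bis(benzyloxy)thiophene | c1scc(OCc2ccccc2)c1OCc1ccccc1 | intermediate
5 | 3,4-bis(benzyloxy)-2,5-dibromothiophene | Brc1sc(Br)c(OCc2ccccc2)c1OCc1ccccc1 | intermediate
6 | 3,4-bis(benzyloxy)-2,5-dibromothiophene 1-oxide | O=S1C(Br)=C(OCc2ccccc2)C(OCc2ccccc2)=C1Br | intermediate
7 | 3,4-bis(benzyloxy)-2,5-dibromothiophene 1,1-dioxide | O=S1(=O)C(Br)=C(OCc2ccccc2)C(OCc2ccccc2)=C1Br | intermediate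
8 | 5,6-bis(benzyloxy)-1,3,4-tribromo-2-{[(3-bromoprop-2-yn-1-yl)oxy]methyl}-7-thiabicyclo[2.2.1]hepta-2,5-diene 7,7-dioxide (racemic) | O=S1(=O)C2(Br)C(COCC#CBr)=C(Br)C1(Br)C(OCc1ccccc1)=C2OCc1ccccc1 | intermediate
9 | 1,2-bis(benzyloxy)-3,4,6-tribromo-5-{[(3-bromoprop-2-yn-1-yl)oxy]methyl}benzene | BrC#CCOCc1c(Br)c(Br)c(OCc2ccccc2)c(OCc2ccccc2)c1Br | intermediate
10 | 5,6-bis(benzyloxy)-1,3,4-tribromo-2-({[4,5-bis(benzyloxy)-2,3,6-tribromobenzyl]oxy}methyl)-7-thiabicyclo[2.2.1]hepta-2,5-diene 7,7-dioxide (racemic) | O=S1(=O)C2(Br)C(COCc3c(Br)c(Br)c(OCc4ccccc4)c(OCc4ccccc4)c3Br)=C(Br)C1(Br)C(OCc1ccccc1)=C2OCc1ccccc1 | intermediate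
11 | bis[4,5-bis(benzyloxy)-2,3,6-tribromobenzyl] ether | Brc1c(Br)c(OCc2ccccc2)c(OCc2ccccc2)c(Br)c1COCc1c(Br)c(Br)c(OCc2ccccc2)c(OCc2ccccc2)c1Br | intermediate
12 | bis[(4,5,7-tribromo-2-chloro-1,3,2-benzodioxaborol-6-yl)methyl] ether | ClB1Oc2c(Br)c(Br)c(COCc3c(Br)c(Br)c4OB(Cl)Oc4c3Br)c(Br)c2O1 | intermediate
13 | bis(2,3,6-tribromo-4,5-dihydroxybenzyl) ether | Oc1c(O)c(Br)c(COCc2c(Br)c(O)c(O)c(Br)c2Br)c(Br)c1Br | target

**Step count:** 6 steps in total; the longest linear sequence is 5 steps (steps 2 to 6).

**Steps most likely to fail**

1. Step 5 (key step). The internal, bromine-capped alkyne may add too slowly, so that the diene decomposes thermally before both cycloadditions are complete. The fallback sets out from 7 and uses dipropargyl ether 1 in place of 2, moving the introduction of the C2 bromine to the end. The less hindered terminal alkynes should give bis[3,4-bis(benzyloxy)-2,5-dibromobenzyl] ether F1 under the conditions of step 5. Debenzylation as in step 6 would give bis(2,5-dibromo-3,4-dihydroxybenzyl) ether F2. The one free ring position of each catechol, para to a hydroxyl group, would then be brominated (Br2, 2.1 equiv, NaOAc, AcOH–CH2Cl2, 10 °C, Na2S2O4 wash), which comes back to the route at 13.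

2. Step 4. The oxidant may attack the electron-rich enol ether carbons or the benzyl CH2 groups instead of sulfur, or the isolated dioxide may hydrolyse. The fallback sets out from 5 and 2 and does not isolate a diene at all. Compound 5 would be oxidised only to the 1-oxide 6 in the presence of 2 (mCPBA, 2.4 equiv, BF3·OEt2, CH2Cl2, −20 °C). The 1-oxide, a more reactive diene than the dioxide, would be trapped by cycloaddition as it forms, and loss of sulfur monoxide would lead through 9 to 11, where the route is rejoined.

3. Step 6. The Lewis acid may ionise the central dibenzylic C–O bond along with the O-benzyl groups, or leave some of the hindered benzyl groups in place. The fallback sets out from 2 and carries the catechol oxygens as methoxymethyl acetals, which are removed by dilute protic acid. Commercial diethyl 3,4-dihydroxythiophene-2,5-dicarboxylate F3 would be alkylated (MOMCl, iPr2NEt, CH2Cl2) to diethyl 3,4-bis(methoxymethoxy)thiophene-2,5-dicarboxylate F4. Saponification (NaOH, aqueous EtOH; acidification to pH 3–4 at 0 °C) would give 3,4-bis(methoxymethoxy)thiophene-2,5-dicarboxylic acid F5. Bromodecarboxylation (NBS, DMF, rt) would give 2,5-dibromo-3,4-bis(methoxymethoxy)thiophene F6. Oxidation as in step 4 would give 2,5-dibromo-3,4-bis(methoxymethoxy)thiophene 1,1-dioxide F7. Cycloaddition with 2 as in step 5 would give bis[2,3,6-tribromo-4,5-bis(methoxymethoxy)benzyl] ether F8. Treatment with 2 M HCl in THF–H2O at rt would then release 13, where the fallback comes back to the route.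

**Further compounds**
F1 | step 5 | bis[3,4-bis(benzyloxy)-2,5-dibromobenzyl] ether | Brc1c(COCc2cc(Br)c(OCc3ccccc3)c(OCc3ccccc3)c2Br)cc(Br)c(OCc2ccccc2)c1OCc1ccccc1
F2 | step 5 | bis(2,5-dibromo-3,4-dihydroxybenzyl) ether | Oc1c(O)c(Br)c(COCc2cc(Br)c(O)c(O)c2Br)cc1Br
F0 | step 4 | none | none
F3 | step 6 | diethyl 3,4-dihydroxythiophene-2,5-dicarboxylate | CCOC(=O)c1sc(C(=O)OCC)c(O)c1O
F4 | step 6 | diethyl 3,4-bis(methoxymethoxy)thiophene-2,5-dicarboxylate | CCOC(=O)c1sc(C(=O)OCC)c(OCOC)c1OCOC
F5 | step 6 | 3,4-bis(methoxymethoxy)thiophene-2,5-dicarboxylic acid | COCOc1c(C(=O)O)sc(C(=O)O)c1OCOC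
F6 | step 6 | 2,5-dibromo-3,4-bis(methoxymethoxy)thiophene | COCOc1c(Br)sc(Br)c1OCOC
F7 | step 6 | 2,5-dibromo-3,4-bis(methoxymethoxy)thiophene 1,1-dioxide | COCOC1=C(Br)S(=O)(=O)C(Br)=C1OCOC
F8 | step 6 | bis[2,3,6-tribromo-4,5-bis(methoxymethoxy)benzyl] ether | COCOc1c(OCOC)c(Br)c(COCc2c(Br)c(OCOC)c(OCOC)c(Br)c2Br)c(Br)c1Br
A1 | direct plan | 4-methylcatechol (4-methylbenzene-1,2-diol) | Cc1ccc(O)c(O)c1
A2 | direct plan | 3,4,6-tribromo-5-methylbenzene-1,2-diol | Cc1c(Br)c(Br)c(O)c(O)c1Br
A3 | direct plan | 3,4,6-tribromo-5-methylcyclohexa-3,5-diene-1,2-dione | CC1=C(Br)C(=O)C(=O)C(Br)=C1Br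
A4 | direct plan | 2,3,5-tribromo-6-hydroxy-4-methylidenecyclohexa-2,5-dien-1-one | C=C1C(Br)=C(O)C(=O)C(Br)=C1Br
A5 | direct plan | 3,4,6-tribromo-5-(hydroxymethyl)benzene-1,2-diol | OCc1c(Br)c(Br)c(O)c(O)c1Br
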